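## Retrosynthetic overview

1. Target 18 ⇐ keto acid 16 by two late α-methylations of the cyclopentanone (C1, C3; the all-trans arrangement is the thermodynamic one).
2. 16 ⇐ spiro-dithiane aldehyde 14 (CHO → CO2H, dithiane → C=O).
3. 14 ⇐ achiral all-E tetraenal 13 by one catalytic enantioselective iminium Diels–Alder reaction. It forms C4–C5 and C3a–C7a, so the cyclohexene and the cyclopentane ring close in the same step, with all four ring stereocentres.
4. 13 ⇐ dithiane 5 (two differentiated C2 arms) by iterative E-selective Wittig/HWE olefinations; 5 ⇐ 1,3-dithiane + BrCH2CH(OMe)2 + oxirane.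

Assumption: ylide 7 is a catalogue reagent; the facial sense of the new catalyst in step 9 is assigned from an ion-pair model (if it proves opposite, the pseudo-enantiomeric quinidine-derived amine/(S)-TRIP pair is used in the same step); anions made in the flask by a base and catalyst-bound iminium ions are treated as reagent-level species and are not numbered.

## Route

Step 1
Reactants: 1 1,3-dithiane; 2 2-bromo-1,1-dimethoxyethane
Product: 3 2-(2,2-dimethoxyethyl)-1,3-dithiane
Conditions: n-BuLi, THF, −30 °C; then 2, −30 °C → rt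
Reagents that add atoms: none
Why: Corey–Seebach alkylation, the lithiated dithiane displacing the primary bromide by SN2; no stereocentre.

Step 2
Reactants: 3 2-(2,2-dimethoxyethyl)-1,3-dithiane; 4 oxirane
Product: 5 2-[2-(2,2-dimethoxyethyl)-1,3-dithian-2-yl]ethan-1-ol
Conditions: n-BuLi, THF, −25 °C, 3 h; then 4, −25 → 0 °C; H2O
Reagents that add atoms: none
Why: second Corey–Seebach lithiation and SN2 opening of the epoxide give an achiral quaternary dithiane whose two C2 arms (free alcohol, dimethyl acetal) can be unmasked separately.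

Step 3
Reactants: 5 2-[2-(2,2-dimethoxyethyl)-1,3-dithian-2-yl]ethan-1-ol
Product: 6 [2-(2,2-dimethoxyethyl)-1,3-dithian-2-yl]acetaldehyde
Conditions: Dess–Martin periodinane, pyridine, CH2Cl2, 0 °C → rt; used crude
Reagents that add atoms: none
Why: Dess–Martin oxidation of the primary alcohol; the buffered, non-aqueous conditions leave the dithiane and the acetal intact.

Step 4
Reactants: 6 [2-(2,2-dimethoxyethyl)-1,3-dithian-2-yl]acetaldehyde; 7 2-(triphenylphosphoranylidene)butanal
Product: 8 (2E)-4-[2-(2,2-dimethoxyethyl)-1,3-dithian-2-yl]-2-ethylbut-2-enal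
Conditions: 7 (1.2 equiv), toluene, 70 °C
Reagents that add atoms: none
Why: Wittig olefination with a stabilised α-formyl ylide gives the trisubstituted enal with the usual high E selectivity.

Step 5
Reactants: 8 (2E)-4-[2-(2,2-dimethoxyethyl)-1,3-dithian-2-yl]-2-ethylbut-2-enal; 7 2-(triphenylphosphoranylidene)butanal
Product: 9 (2E,4E)-6-[2-(2,2-dimethoxyethyl)-1,3-dithian-2-yl]-2,4-diethylhexa-2,4-dienal
Conditions: 7 (1.5 equiv), toluene, 105 °C, 24 h
Reagents that add atoms: none
Why: second Wittig homologation with the same stabilised ylide (E-selective); the more conjugated dienal 9 is less electrophilic than 8, which limits over-homologation.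

Step 6
Reactants: 9 (2E,4E)-6-[2-(2,2-dimethoxyethyl)-1,3-dithian-2-yl]-2,4-diethylhexa-2,4-dienal; 10 diethyl benzylphosphonate
Product: 11 2-(2,2-dimethoxyethyl)-2-[(2E,4E,6E)-3,5-diethyl-7-phenylhepta-2,4,6-trien-1-yl]-1,3-dithiane
Conditions: 10, NaH, THF, 0 °C; then 9, 0 °C → rt
Reagents that add atoms: none
Why: Horner–Wadsworth–Emmons olefination with a benzylic phosphonate gives the E-styryl terminus and completes the all-E triene.

Step 7
Reactants: 11 2-(2,2-dimethoxyethyl)-2-[(2E,4E,6E)-3,5-diethyl-7-phenylhepta-2,4,6-trien-1-yl]-1,3-dithiane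
Product: 12 {2-[(2E,4E,6E)-3,5-diethyl-7-phenylhepta-2,4,6-trien-1-yl]-1,3-dithian-2-yl}acetaldehyde
Conditions: TsOH·H2O (10 mol%), acetone/H2O 9:1, rt
Reagents that add atoms: water, O
Why: mild acid-catalysed acetal hydrolysis; the dithiane is inert to dilute Brønsted acid and the short, cold exposure spares the triene.

Step 8
Reactants: 12 {2-[(2E,4E,6E)-3,5-diethyl-7-phenylhepta-2,4,6-trien-1-yl]-1,3-dithian-2-yl}acetaldehyde; 7 2-(triphenylphosphoranylidene)butanal
Product: 13 (2E)-4-{2-[(2E,4E,6E)-3,5-diethyl-7-phenylhepta-2,4,6-trien-1-yl]-1,3-dithian-2-yl}-2-ethylbut-2-enal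
Conditions: 7 (1.3 equiv), BHT, CH2Cl2, 40 °C; filtered through silica and used at once
Reagents that add atoms: none
Why: third E-selective Wittig olefination installs the α-ethyl enal dienophile, and the temperature is held at 40 °C to keep the uncatalysed cycloaddition of 13 slow.

Step 9
Reactants: 13 (2E)-4-{2-[(2E,4E,6E)-3,5-diethyl-7-phenylhepta-2,4,6-trien-1-yl]-1,3-dithian-2-yl}-2-ethylbut-2-enal
Product: 14 (3a′R,4′S,5′R,7a′R)-4′,5′,7′-triethyl-5′-[(E)-2-phenylethenyl]-1′,3′,3a′,4′,5′,7a′-hexahydrospiro[1,3-dithiane-2,2′-indene]-4′-carbaldehyde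
Conditions: 9-amino(9-deoxy)epi-quinine (20 mol%), (R)-TRIP (40 mol%), H2O (2 equiv), toluene, 20 °C, 48 h
Reagents that add atoms: none
Why: Proposed new method: the primary amine condenses with the α-ethyl enal to an (E)-configured s-trans iminium ion paired with the bulky chiral phosphate, which lowers the dienophile LUMO enough for the tethered triene (gem-disubstituted dithiane tether, Thorpe–Ingold help) to add at 20 °C; the ion pair blocks one π-face, so the endo transition state (C=N+ under the diene, α-ethyl exo, trans ring fusion) sets C3a′, C4′, C5′ and C7a′ in one event, including the two adjacent quaternary carbons, and hydrolysis frees the catalyst; the closest known reaction types are the imidazolidinone (secondary amine) iminium-catalysed intramolecular Diels–Alder reaction of α-unsubstituted trienals and primary-amine/chiral-phosphate iminium activation of α-branched enals, neither shown for an α-branched enal in an intramolecular Diels–Alder reaction or for building vicinal quaternary centres.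

Step 10
Reactants: 14 (3a′R,4′S,5′R,7a′R)-4′,5′,7′-triethyl-5′-[(E)-2-phenylethenyl]-1′,3′,3a′,4′,5′,7a′-hexahydrospiro[1,3-dithiane-2,2′-indene]-4′-carbaldehyde
Product: 16 (3aR,4S,5R,7aR)-4,5,7-triethyl-2-oxo-5-[(E)-2-phenylethenyl]-2,3,3a,4,5,7a-hexahydro-1H-indene-4-carboxylic acid, via dithiane carboxylic acid 15 (not isolated)
Conditions: NaClO2 (6 equiv), NaH2PO4, 2-methyl-2-butene (excess), THF/MeOH/H2O, 0 °C → rt
Reagents that add atoms: sodium chlorite, [O-]Cl=O.[Na+]; water, O
Why: Pinnick oxidation turns the neopentyl aldehyde into the acid and the same chlorite reagent then cleaves the dithiane oxidatively (S-oxidation, then hydrolysis), while 2-methyl-2-butene scavenges HOCl and protects the alkenes; no stereocentre is touched because C4 has no α-hydrogen.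

Step 11
Reactants: 16 (3aR,4S,5R,7aR)-4,5,7-triethyl-2-oxo-5-[(E)-2-phenylethenyl]-2,3,3a,4,5,7a-hexahydro-1H-indene-4-carboxylic acid
Product: 18 norspiculoic acid A (1R,3R,3aS,4S,5R,7aS)-4,5,7-triethyl-1,3-dimethyl-2-oxo-5-[(E)-2-phenylethenyl]-2,3,3a,4,5,7a-hexahydro-1H-indene-4-carboxylic acid, via monomethyl keto acid 17 (not isolated)
Conditions: LDA (2.2 equiv), THF, −78 °C; MeI (1.1 equiv); LDA (1.2 equiv), −78 °C; MeI (1.5 equiv), → −20 °C; then DBU, MeOH, rt; 1 M HCl
Reagents that add atoms: iodomethane, CI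
Why: two kinetic enolate alkylations (the lithium carboxylate is inert to MeI at low temperature; the second deprotonation takes the remaining CH2), each methyl entering anti to the neighbouring ring-fusion substituent, and DBU equilibration then secures the thermodynamically preferred all-trans C1/C3 configuration (1R,3R).

## Compound list

1 | 1,3-dithiane | C1CSCSC1 | starting material
2 | 2-bromo-1,1-dimethoxyethane | COC(CBr)OC | starting material
3 | 2-(2,2-dimethoxyethyl)-1,3-dithiane | COC(CC1SCCCS1)OC | intermediate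
4 | oxirane | C1CO1 | starting material
5 | 2-[2-(2,2-dimethoxyethyl)-1,3-dithian-2-yl]ethan-1-ol | COC(CC1(CCO)SCCCS1)OC | intermediate
6 | [2-(2,2-dimethoxyethyl)-1,3-dithian-2-yl]acetaldehyde | COC(CC1(CC=O)SCCCS1)OC | intermediate
7 | 2-(triphenylphosphoranylidene)butanal | CCC(C=O)=P(c1ccccc1)(c1ccccc1)c1ccccc1 | starting material
8 | (2E)-4-[2-(2,2-dimethoxyethyl)-1,3-dithian-2-yl]-2-ethylbut-2-enal | CC/C(C=O)=C\CC1(CC(OC)OC)SCCCS1 | intermediate
9 | (2E,4E)-6-[2-(2,2-dimethoxyethyl)-1,3-dithian-2-yl]-2,4-diethylhexa-2,4-dienal | CC/C(C=O)=C\C(CC)=C\CC1(CC(OC)OC)SCCCS1 | intermediate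
10 | diethyl benzylphosphonate | CCOP(=O)(Cc1ccccc1)OCC | starting material
11 | 2-(2,2-dimethoxyethyl)-2-[(2E,4E,6E)-3,5-diethyl-7-phenylhepta-2,4,6-trien-1-yl]-1,3-dithiane | COC(CC1(C/C=C(CC)/C=C(CC)/C=C/c2ccccc2)SCCCS1)OC | intermediate
12 | {2-[(2E,4E,6E)-3,5-diethyl-7-phenylhepta-2,4,6-trien-1-yl]-1,3-dithian-2-yl}acetaldehyde | O=CCC1(C/C=C(CC)/C=C(CC)/C=C/c2ccccc2)SCCCS1 | intermediate
13 | (2E)-4-{2-[(2E,4E,6E)-3,5-diethyl-7-phenylhepta-2,4,6-trien-1-yl]-1,3-dithian-2-yl}-2-ethylbut-2-enal | CC/C(C=O)=C\CC1(C/C=C(CC)/C=C(CC)/C=C/c2ccccc2)SCCCS1 | intermediate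
14 | (3a′R,4′S,5′R,7a′R)-4′,5′,7′-triethyl-5′-[(E)-2-phenylethenyl]-1′,3′,3a′,4′,5′,7a′-hexahydrospiro[1,3-dithiane-2,2′-indene]-4′-carbaldehyde | CCC1=C[C@](/C=C/c2ccccc2)(CC)[C@@](CC)(C=O)[C@H]2[C@H]1CC1(SCCCS1)C2 | intermediate
15 | (3a′R,4′S,5′R,7a′R)-4′,5′,7′-triethyl-5′-[(E)-2-phenylethenyl]-1′,3′,3a′,4′,5′,7a′-hexahydrospiro[1,3-dithiane-2,2′-indene]-4′-carboxylic acid | CCC1=C[C@](/C=C/c2ccccc2)(CC)[C@@](CC)(C(=O)O)[C@H]2[C@H]1CC1(SCCCS1)C2 | intermediate (not isolated)
16 | (3aR,4S,5R,7aR)-4,5,7-triethyl-2-oxo-5-[(E)-2-phenylethenyl]-2,3,3a,4,5,7a-hexahydro-1H-indene-4-carboxylic acid | CCC1=C[C@](/C=C/c2ccccc2)(CC)[C@@](CC)(C(=O)O)[C@H]2[C@H]1CC(=O)C2 | intermediate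
17 | (1R,3aR,4S,5R,7aS)-4,5,7-triethyl-1-methyl-2-oxo-5-[(E)-2-phenylethenyl]-2,3,3a,4,5,7a-hexahydro-1H-indene-4-carboxylic acid (C1-methyl regioisomer shown; the C3-methyl isomer converges on 18) | CCC1=C[C@](/C=C/c2ccccc2)(CC)[C@@](CC)(C(=O)O)[C@H]2[C@H]1[C@@H](C)C(=O)C2 | intermediate (not isolated)
18 | norspiculoic acid A, (1R,3R,3aS,4S,5R,7aS)-4,5,7-triethyl-1,3-dimethyl-2-oxo-5-[(E)-2-phenylethenyl]-2,3,3a,4,5,7a-hexahydro-1H-indene-4-carboxylic acid | CCC1=C[C@](/C=C/c2ccccc2)(CC)[C@@](CC)(C(=O)O)[C@H]2[C@H]1[C@@H](C)C(=O)[C@@H]2C | target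

## Step count and risk

Total steps: 11. Longest linear sequence: 11 (from 1). Compounds 1–13 contain no stereocentre; the first four are set in step 9 and the last two in step 11.

Steps most likely to fail:

Step 9 (the proposed new reaction). Iminium formation from the α-branched enal may be slow, γ-deprotonation to a dienamine could scramble the enal geometry, and facial control in forming two adjacent quaternary carbons is untested. Fallback with known chemistry: setting out from 13, the uncatalysed thermal intramolecular Diels–Alder reaction (toluene, 90 °C, BHT), known for this class of all-E polyenes and passing through the same endo, trans-fused transition state, gives the racemic spiro-aldehyde rac-14 F1. The step-10 chlorite conditions convert it into the racemic keto acid rac-16 F2, which is resolved by preparative SFC on a chiral stationary phase. The route is rejoined at 16.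

Step 11 (one-pot double methylation of the keto acid). Risks are geminal or incomplete methylation, enolate equilibration and O-methylation of the carboxylate. Fallback: setting out from 16, condensation with 1,1-dimethylhydrazine (AcOH cat., EtOH, 60 °C) gives the dimethylhydrazone of 16 F3. Two separate rounds of LDA/MeI on the aza-enolate, which alkylates once per round at the less substituted α-carbon, give the dimethylhydrazone of 18 F4. Hydrolysis (aqueous CuCl2, THF) followed by DBU/MeOH equilibration returns the route at 18.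

Step 8 (last Wittig reaction). The α-formyl ylide is sluggish at 40 °C, and heating harder would start the uncatalysed, racemic cycloaddition of 13 and erode the ee of step 9. Fallback: setting out from 12, Horner–Wadsworth–Emmons reaction with triethyl 2-phosphonobutanoate (NaH, THF, 0 °C) gives the E-enoate F5. DIBAL-H (CH2Cl2, −78 °C) reduces it to the allylic alcohol F6, and MnO2 (CH2Cl2, rt) oxidises this to the enal, returning the route at 13 without ever heating the tetraene.

## Further compounds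

F1 | step 9 | rac-14, 1:1 mixture of 14 and its enantiomer | CCC1=C[C@](/C=C/c2ccccc2)(CC)[C@@](CC)(C=O)[C@H]2[C@H]1CC1(SCCCS1)C2.CCC1=C[C@@](/C=C/c2ccccc2)(CC)[C@](CC)(C=O)[C@@H]2[C@@H]1CC1(SCCCS1)C2
F2 | step 9 | rac-16, 1:1 mixture of 16 and its enantiomer | CCC1=C[C@](/C=C/c2ccccc2)(CC)[C@@](CC)(C(=O)O)[C@H]2[C@H]1CC(=O)C2.CCC1=C[C@@](/C=C/c2ccccc2)(CC)[C@](CC)(C(=O)O)[C@@H]2[C@@H]1CC(=O)C2
F3 | step 11 | dimethylhydrazone of 16, (3aR,4S,5R,7aR)-2-(2,2-dimethylhydrazinylidene)-4,5,7-triethyl-5-[(E)-2-phenylethenyl]-2,3,3a,4,5,7a-hexahydro-1H-indene-4-carboxylic acid | CCC1=C[C@](/C=C/c2ccccc2)(CC)[C@@](CC)(C(=O)O)[C@H]2[C@H]1CC(=NN(C)C)C2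
F4 | step 11 | dimethylhydrazone of 18, (1R,3R,3aS,4S,5R,7aS)-2-(2,2-dimethylhydrazinylidene)-4,5,7-triethyl-1,3-dimethyl-5-[(E)-2-phenylethenyl]-2,3,3a,4,5,7a-hexahydro-1H-indene-4-carboxylic acid (α-epimers converge on hydrolysis and equilibration) | CCC1=C[C@](/C=C/c2ccccc2)(CC)[C@@](CC)(C(=O)O)[C@H]2[C@H]1[C@@H](C)C(=NN(C)C)[C@@H]2C
F5 | step 8 | ethyl (2E)-4-{2-[(2E,4E,6E)-3,5-diethyl-7-phenylhepta-2,4,6-trien-1-yl]-1,3-dithian-2-yl}-2-ethylbut-2-enoate | CCOC(=O)/C(CC)=C/CC1(C/C=C(CC)/C=C(CC)/C=C/c2ccccc2)SCCCS1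
F6 | step 8 | (2E)-4-{2-[(2E,4E,6E)-3,5-diethyl-7-phenylhepta-2,4,6-trien-1-yl]-1,3-dithian-2-yl}-2-ethylbut-2-en-1-ol | OC/C(CC)=C/CC1(C/C=C(CC)/C=C(CC)/C=C/c2ccccc2)SCCCS1
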